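**Assumption:** the oxepine is taken to arise in Nature by intramolecular oxa-Michael addition of the C14 allylic hydroxyl onto the C2=C3 aroylacrylate of an oxidised farnesyl-hydroquinone. Farnesyl numbering is used below: C1 = aryl ketone carbon, C3 = carboxyl-bearing carbon, C14 = CH2–O on C7, C12 = terminal CH2OH.

## Retrosynthetic overview

1. Target ⇐ one-pot ester hydrolysis and MOM removal of the (R)-oxepine methyl ester.
2. Oxepine ⇐ catalyst-controlled 7-exo oxa-Michael addition of the free C14–OH to the open-chain (E)-aroylacrylate, setting the C3 quaternary centre.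
3. Aroylacrylate ⇐ B-alkyl Suzuki coupling of an enol triflate (bis-MOM 2′,5′-dihydroxyacetophenone + dimethyl oxalate) with the 9-BBN adduct of a (Z)-dienediol.
4. Dienediol ⇐ Stille vinylation, SeO2 oxidation and Cu-catalysed anti-carbomagnesiation/iodination of propargyl alcohol with homoprenylmagnesium bromide (fixes the Z-alkene).
5. Ring order: the benzene ring is bought; the tetrahydrooxepine is the only ring made, in the penultimate step.

## Route

Step 1
Reactants: 1 prop-2-yn-1-ol; 2 5-bromo-2-methylpent-2-ene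
Product: 5 (2Z)-2-(iodomethylidene)-6-methylhept-5-en-1-ol, via homoprenylmagnesium bromide 3 (not isolated), via alkenylmagnesium alkoxide 4 (not isolated)
Conditions: 2 (2.3 equiv), Mg, THF, rt; add to 1 (1.0 equiv), CuI (10 mol%), Et2O/THF, −10 °C → rt, 14 h; I2 (1.4 equiv), −78 → 0 °C; 1 M HCl work-up
Reagents that add atoms: iodine, II
Why: Cu-catalysed anti-carbomagnesiation of the propargylic alkoxide (Duboudin–Jousseaume) puts the homoprenyl group on C2 and magnesium on C3 cis to CH2O through a five-membered chelate, and iodinolysis with retention fixes the Z-trisubstituted alkene that later becomes the ring alkene.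

Step 2
Reactants: 5 (2Z)-2-(iodomethylidene)-6-methylhept-5-en-1-ol
Product: 6 (2E,6Z)-6-(iodomethylidene)-2-methylhept-2-ene-1,7-diol
Conditions: SeO2 (0.2 equiv), t-BuOOH (2.5 equiv, 5.5 M in decane), salicylic acid (0.1 equiv), CH2Cl2, 0 °C → rt, stop at ~60% conversion, recycle 5
Reagents that add atoms: tert-butyl hydroperoxide, CC(C)(C)OO (stoichiometric oxygen source); selenium dioxide, O=[Se]=O (catalytic oxygen carrier)
Why: Sharpless SeO2/t-BuOOH allylic oxidation (ene reaction then [2,3]-shift) attacks only the electron-rich trisubstituted alkene and oxidises its E-methyl group to the (E)-allylic alcohol, while the iodo-alkene with its allylic oxygen is deactivated.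

Step 3
Reactants: 6 (2E,6Z)-6-(iodomethylidene)-2-methylhept-2-ene-1,7-diol; 7 tributyl(ethenyl)stannane
Product: 8 (2E,6Z)-6-(hydroxymethyl)-2-methylnona-2,6,8-trien-1-ol
Conditions: PdCl2(MeCN)2 (5 mol%), DMF, 25 °C, dark
Reagents that add atoms: none
Why: Stille coupling of an alkenyl iodide with a vinylstannane runs at room temperature with retention of alkene geometry and tolerates free alcohols.

Step 4
Reactants: 9 1-(2,5-dihydroxyphenyl)ethan-1-one
Product: 10 1-[2,5-bis(methoxymethoxy)phenyl]ethan-1-one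
Conditions: NaH (2.4 equiv), MOMCl (2.6 equiv), DMF, 0 °C → rt
Reagents that add atoms: chloromethyl methyl ether, COCCl
Why: Williamson-type O-alkylation of both phenoxides gives base-stable MOM acetals, which later stop the ortho-phenol from adding to the enone (no chromanone formation).

Step 5
Reactants: 10 1-[2,5-bis(methoxymethoxy)phenyl]ethan-1-one; 11 dimethyl oxalate
Product: 12 methyl (2Z)-4-[2,5-bis(methoxymethoxy)phenyl]-2-hydroxy-4-oxobut-2-enoate
Conditions: NaOMe (2 equiv), MeOH/THF, 0 → 45 °C; AcOH quench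
Reagents that add atoms: none
Why: Crossed Claisen condensation of the methyl ketone enolate with the non-enolisable oxalate is driven by formation of the stabilised diketo-ester enolate, and the product exists as the chelated (Z)-2-enol.

Step 6
Reactants: 12 methyl (2Z)-4-[2,5-bis(methoxymethoxy)phenyl]-2-hydroxy-4-oxobut-2-enoate
Product: 13 methyl (2Z)-4-[2,5-bis(methoxymethoxy)phenyl]-4-oxo-2-{[(trifluoromethyl)sulfonyl]oxy}but-2-enoate
Conditions: NaH (1.1 equiv), CH2Cl2, 0 °C; Tf2O (1.1 equiv), −78 → 0 °C
Reagents that add atoms: trifluoromethanesulfonic anhydride, O=S(=O)(OS(=O)(=O)C(F)(F)F)C(F)(F)F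
Why: Enol triflate formation on the sodium chelate of the 2-enol is expected at the oxygen next to the ester rather than at the hindered aryl ketone oxygen, with the chelate holding the Z geometry; any C4–OTf regioisomer would be separated by chromatography.

Step 7
Reactants: 8 (2E,6Z)-6-(hydroxymethyl)-2-methylnona-2,6,8-trien-1-ol; 13 methyl (2Z)-4-[2,5-bis(methoxymethoxy)phenyl]-4-oxo-2-{[(trifluoromethyl)sulfonyl]oxy}but-2-enoate
Product: 15 methyl (2E)-4-[2,5-bis(methoxymethoxy)phenyl]-2-[(3Z,7E)-9-hydroxy-4-(hydroxymethyl)-8-methylnona-3,7-dien-1-yl]-4-oxobut-2-enoate, via tris-9-BBN alkylborane 14 (not isolated)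
Conditions: 8 (1.15 equiv), 9-BBN (3.1 equiv per 8), THF, 0 °C → rt, 4 h; then 13 (1.0 equiv), PdCl2(dppf) (5 mol%), AsPh3 (10 mol%), powdered K3PO4 (3 equiv), DMF, 25 °C; pH 7 buffer work-up
Reagents that add atoms: none
Why: 9-BBN hydroborates only the monosubstituted alkene of the diene at its terminus and converts both OH groups into O-BBN borinates, and the B-alkyl Suzuki–Miyaura coupling with the electron-poor enol triflate proceeds with retention to give the (E)-aroylacrylate with the alcohols masked until work-up.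

Step 8
Reactants: 15 methyl (2E)-4-[2,5-bis(methoxymethoxy)phenyl]-2-[(3Z,7E)-9-hydroxy-4-(hydroxymethyl)-8-methylnona-3,7-dien-1-yl]-4-oxobut-2-enoate
Product: 16 methyl (2R)-2-{2-[2,5-bis(methoxymethoxy)phenyl]-2-oxoethyl}-6-[(3E)-5-hydroxy-4-methylpent-3-en-1-yl]-2,3,4,7-tetrahydrooxepine-2-carboxylate
Conditions: N-[3,5-bis(trifluoromethyl)phenyl]squaramide derived from 9-amino-9-deoxy-epi-quinine or 9-amino-9-deoxy-epi-quinidine (10 mol%; the pseudo-enantiomer that gives 16), toluene (0.02 M), 4 Å MS, 0 °C → rt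
Reagents that add atoms: none
Why: Proposed new method: in this asymmetric intramolecular oxa-Michael addition the squaramide N–H bonds hold the aryl ketone of the (E)-aroylacrylate while the quinuclidine acts as general base for the C14 allylic OH, which adds 7-exo-trig to the ester-bearing alkene carbon (β to the ketone, the more activated position) on its Re face (CO2Me > CH= > CH2) to give the (R) tetrasubstituted ether centre under kinetic control, the cis-alkene in the tether preorganising ring closure and the remote C12–OH being unable to compete (11-membered ring); the closest known reactions are cinchona amine–thiourea/squaramide-catalysed enantioselective oxa-Michael cycloetherifications of hydroxy enones to tetrahydrofurans and tetrahydropyrans, extended here to a seven-membered ring and a fully substituted carbon.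

Step 9
Reactants: 16 methyl (2R)-2-{2-[2,5-bis(methoxymethoxy)phenyl]-2-oxoethyl}-6-[(3E)-5-hydroxy-4-methylpent-3-en-1-yl]-2,3,4,7-tetrahydrooxepine-2-carboxylate
Product: 18 (2R)-2-[2-(2,5-dihydroxyphenyl)-2-oxoethyl]-6-[(3E)-5-hydroxy-4-methylpent-3-en-1-yl]-2,3,4,7-tetrahydrooxepine-2-carboxylic acid, via bis-MOM carboxylic acid 17 (not isolated)
Conditions: LiOH·H2O (4 equiv), degassed THF/H2O 3:1, 0 °C → rt; then aq. HCl to ~1.5 M, 35 °C, Ar
Reagents that add atoms: lithium hydroxide, [Li+].[OH-]
Why: Saponification of the activated α-alkoxy methyl ester at 0 °C should outrun enolisation/β-elimination of the β-alkoxy ketone, and acid hydrolysis of the two aryl MOM acetals in the same pot frees the hydroquinone without touching the quaternary stereocentre.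

## Compound list

1 | prop-2-yn-1-ol | C#CCO | starting material
2 | 5-bromo-2-methylpent-2-ene | CC(C)=CCCBr | starting material
3 | (4-methylpent-3-en-1-yl)magnesium bromide | CC(C)=CCC[Mg]Br | intermediate (not isolated)
4 | bromomagnesium (2Z)-2-[(bromomagnesio)methylidene]-6-methylhept-5-en-1-olate | CC(C)=CCC/C(CO[Mg]Br)=C/[Mg]Br | intermediate (not isolated)
5 | (2Z)-2-(iodomethylidene)-6-methylhept-5-en-1-ol | CC(C)=CCC/C(CO)=C/I | intermediate
6 | (2E,6Z)-6-(iodomethylidene)-2-methylhept-2-ene-1,7-diol | C/C(=C\CC/C(CO)=C/I)CO | intermediate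
7 | tributyl(ethenyl)stannane | C=C[Sn](CCCC)(CCCC)CCCC | starting material
8 | (2E,6Z)-6-(hydroxymethyl)-2-methylnona-2,6,8-trien-1-ol | C/C(=C\CC/C(CO)=C/C=C)CO | intermediate
9 | 1-(2,5-dihydroxyphenyl)ethan-1-one | CC(=O)c1cc(O)ccc1O | starting material
10 | 1-[2,5-bis(methoxymethoxy)phenyl]ethan-1-one | CC(=O)c1cc(OCOC)ccc1OCOC | intermediate
11 | dimethyl oxalate | COC(=O)C(=O)OC | starting material
12 | methyl (2Z)-4-[2,5-bis(methoxymethoxy)phenyl]-2-hydroxy-4-oxobut-2-enoate | COC(=O)/C(O)=C/C(=O)c1cc(OCOC)ccc1OCOC | intermediate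
13 | methyl (2Z)-4-[2,5-bis(methoxymethoxy)phenyl]-4-oxo-2-{[(trifluoromethyl)sulfonyl]oxy}but-2-enoate | COC(=O)/C(OS(=O)(=O)C(F)(F)F)=C/C(=O)c1cc(OCOC)ccc1OCOC | intermediate
14 | tris-9-BBN adduct of 8: B-[(3Z,7E)-nona-3,7-dien-1-yl]-9-BBN carrying 8-methyl, 9-(9-BBN-oxy) and 4-[(9-BBN-oxy)methyl] | C/C(=C\CC/C(COB1C2CCCC1CCC2)=C/CCB1C2CCCC1CCC2)COB1C2CCCC1CCC2 | intermediate (not isolated)
15 | methyl (2E)-4-[2,5-bis(methoxymethoxy)phenyl]-2-[(3Z,7E)-9-hydroxy-4-(hydroxymethyl)-8-methylnona-3,7-dien-1-yl]-4-oxobut-2-enoate | COC(=O)/C(CC/C=C(\CO)CC/C=C(\C)CO)=C/C(=O)c1cc(OCOC)ccc1OCOC | intermediate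
16 | methyl (2R)-2-{2-[2,5-bis(methoxymethoxy)phenyl]-2-oxoethyl}-6-[(3E)-5-hydroxy-4-methylpent-3-en-1-yl]-2,3,4,7-tetrahydrooxepine-2-carboxylate | C/C(=C\CCC1=CCC[C@@](CC(=O)c2cc(OCOC)ccc2OCOC)(C(=O)OC)OC1)CO | intermediate
17 | (2R)-2-{2-[2,5-bis(methoxymethoxy)phenyl]-2-oxoethyl}-6-[(3E)-5-hydroxy-4-methylpent-3-en-1-yl]-2,3,4,7-tetrahydrooxepine-2-carboxylic acid (lithium salt in the flask) | C/C(=C\CCC1=CCC[C@@](CC(=O)c2cc(OCOC)ccc2OCOC)(C(=O)O)OC1)CO | intermediate (not isolated)
18 | (2R)-2-[2-(2,5-dihydroxyphenyl)-2-oxoethyl]-6-[(3E)-5-hydroxy-4-methylpent-3-en-1-yl]-2,3,4,7-tetrahydrooxepine-2-carboxylic acid | C/C(=C\CCC1=CCC[C@@](CC(=O)c2cc(O)ccc2O)(C(=O)O)OC1)CO | target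

## Step count and risks

Total steps: 9 (steps 1–3 to dienediol 8, steps 4–6 to triflate 13, steps 7–9 after union).
Longest linear sequence: 6 steps (1/2 → 5 → 6 → 8 → 15 → 16 → 18; equally 9 → 10 → 12 → 13 → 15 → 16 → 18).

Steps most likely to fail:

**Step 8 (asymmetric oxa-Michael).** A seven-membered ring closing onto a fully substituted carbon may be slow or poorly selective with an amine base. A more basic bifunctional iminophosphorane of the same design is the first thing to tune. The sense of induction must be confirmed on the first run; the two pseudo-enantiomers give mirror-image series. Fallback: setting out from 15, cyclise without stereocontrol using DBU (10 mol%, THF, 0 °C) to the racemic oxepine ester F1. Resolve it by preparative chiral SFC on an amylose phase into 16 and the (S)-oxepine ester F2. F2 is returned to the racemate by DBU-induced retro-oxa-Michael/re-addition and recycled. The route is rejoined at 16.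

**Step 7 (hydroboration/Suzuki union).** If the borinates are cleaved under the basic coupling, the freed C14–OH can cyclise onto the new enone without stereocontrol. The activated triflate may also hydrolyse, or the enone geometry may scramble. Fallback: setting out from 8, silylate both hydroxyls (TESCl, imidazole, CH2Cl2) to the bis-TES triene F3. Hydroborate with 1.1 equiv 9-BBN to the bis-TES alkylborane F4, and couple it with 13 under ordinary aqueous-base Suzuki conditions to the bis-TES enone ester F5. Remove the silyl groups under non-basic conditions (HF·pyridine/pyridine, THF, 0 °C) to rejoin the route at 15.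

**Step 9 (one-pot deprotection).** Hydroxide may trigger retro-oxa-Michael opening, leading to racemisation or, once a phenoxide is present, chromanone formation. The warm acid may also damage the allylic alcohol, and the hydroquinone is air-sensitive. Fallback: setting out from 16, remove the MOM groups first by acid-catalysed transacetalisation in methanol (cat. AcCl, MeOH, 0 °C) to the hydroquinone methyl ester F6. Then cleave the methyl ester without hydroxide by SN2 demethylation (LiI, EtOAc, reflux, Ar) followed by mild acidification, which rejoins the route at 18.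

## Further compounds

F1 | step 8 | methyl (2RS)-2-{2-[2,5-bis(methoxymethoxy)phenyl]-2-oxoethyl}-6-[(3E)-5-hydroxy-4-methylpent-3-en-1-yl]-2,3,4,7-tetrahydrooxepine-2-carboxylate (racemate) | C/C(=C\CCC1=CCCC(CC(=O)c2cc(OCOC)ccc2OCOC)(C(=O)OC)OC1)CO
F2 | step 8 | methyl (2S)-2-{2-[2,5-bis(methoxymethoxy)phenyl]-2-oxoethyl}-6-[(3E)-5-hydroxy-4-methylpent-3-en-1-yl]-2,3,4,7-tetrahydrooxepine-2-carboxylate | C/C(=C\CCC1=CCC[C@](CC(=O)c2cc(OCOC)ccc2OCOC)(C(=O)OC)OC1)CO
F3 | step 7 | triethyl{[(2E,6Z)-2-methyl-6-{[(triethylsilyl)oxy]methyl}nona-2,6,8-trien-1-yl]oxy}silane | C/C(=C\CC/C(CO[Si](CC)(CC)CC)=C/C=C)CO[Si](CC)(CC)CC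
F4 | step 7 | 9-[(3Z,7E)-8-methyl-9-[(triethylsilyl)oxy]-4-{[(triethylsilyl)oxy]methyl}nona-3,7-dien-1-yl]-9-borabicyclo[3.3.1]nonane | C/C(=C\CC/C(CO[Si](CC)(CC)CC)=C/CCB1C2CCCC1CCC2)CO[Si](CC)(CC)CC
F5 | step 7 | methyl (2E)-4-[2,5-bis(methoxymethoxy)phenyl]-2-[(3Z,7E)-8-methyl-9-[(triethylsilyl)oxy]-4-{[(triethylsilyl)oxy]methyl}nona-3,7-dien-1-yl]-4-oxobut-2-enoate | COC(=O)/C(CC/C=C(\CO[Si](CC)(CC)CC)CC/C=C(\C)CO[Si](CC)(CC)CC)=C/C(=O)c1cc(OCOC)ccc1OCOC
F6 | step 9 | methyl (2R)-2-[2-(2,5-dihydroxyphenyl)-2-oxoethyl]-6-[(3E)-5-hydroxy-4-methylpent-3-en-1-yl]-2,3,4,7-tetrahydrooxepine-2-carboxylate | C/C(=C\CCC1=CCC[C@@](CC(=O)c2cc(O)ccc2O)(C(=O)OC)OC1)CO
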